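The retrosynthesis removes the phenol acetates last. The C9H2OH/C7'-OH pair and the O–C9' ether of the oxolane (ring A: O–C7–C8–C8'–C9') both trace back to lactols of one dialdehyde, and so to vinyl groups on C8 and C8'. C7–C8 and C7'–C8' are then cut to two aryl aldehydes and a C6 dienediyl bis(boronate).
Enabling feature: at a common oxidation level, Ar–C7(O)–C8–C9 and Ar–C7'(O)–C8'–C9' are the same unit with the same configuration (7S,8S,7'S,8'S), related by a latent C2 axis through the C8–C8' bond. With C9 written as vinyl, the C7 oxygen and the C8–C8' bond are anti in each half, which is what an (E)-allylboronate delivers. This anti pair appears in the target as the all-cis substitution of ring A.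
Forward, the C6 chain is made first (diol, dibromide, bis(boronate)) and then joined to two aldehydes without ring formation. Oxidative cleavage closes ring A and its twin ring B (O–C7'–C8'–C8–C9) as a cis-fused bis-lactol; ring A is fixed by deoxygenation at C9' and ring B is opened by hydride.
All four stereocentres arise in the double allylboration: C7/C7' from the chiral phosphoric acid (aldehyde face) and C8/C8' from the E,E geometry through the chair. Later steps leave them untouched.
The phenols are carried as acetates. This makes the aldehyde more electrophilic, the arenes more resistant to ozone and the benzylic C–O bonds of the strained all-cis array more resistant to Lewis acid, and it avoids hydrogenolysis next to benzylic oxygen.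

Key step: step 3

Assumption: the sense of induction is carried over from simple allyl and (E)-crotyl pinacolboronates, where the (R)-acid directs the allyl group to the Re face of aryl aldehydes, so the (S)-acid is specified for Si-face attack (7S,7'S); its antipode would be used if the bis(boronate) behaved oppositely.

Step 1
Reactants: 1 hexa-1,5-diene-3,4-diol (divinylglycol; commercial dl/meso mixture)
Product: 2 (2E,4E)-1,6-dibromohexa-2,4-diene
Conditions: PBr3, Et2O, 0 °C → rt; recrystallisation
Reagents that add atoms: phosphorus tribromide, BrP(Br)Br
Why: Bromination of the bis(allylic) diol with PBr3 runs with allylic transposition (SN2' and equilibration of the allylic bromides) to the conjugated, thermodynamically preferred and crystalline E,E primary dibromide, so the stereoisomer mixture of 1 is irrelevant and no stereocentre remains.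

Step 2
Reactants: 2 (2E,4E)-1,6-dibromohexa-2,4-diene; 3 bis(pinacolato)diboron (2.2 equiv)
Product: 5 (2E,4E)-hexa-2,4-diene-1,6-diyl bis(pinacolboronate), via bromo allylboronate 4 (not isolated)
Conditions: Pd2(dba)3 (2.5 mol%), THF, 60 °C
Reagents that add atoms: bis(pinacolato)diboron 3, CC1(C)OB(OC1(C)C)B1OC(C)(C)C(C)(C)O1
Why: This is the palladium-catalysed borylation of allylic halides (Miyaura-type), in which oxidative addition to zerovalent palladium gives a pi-allyl bromide, the diboron transmetalates and C–B reductive elimination at the unhindered terminus keeps the linear E,E skeleton at both ends.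

Step 3
Reactants: 5 (2E,4E)-hexa-2,4-diene-1,6-diyl bis(pinacolboronate); 6 4-formyl-2-methoxyphenyl acetate (O-acetylvanillin; 2.2 equiv)
Product: 9 (1S,2R,3R,4S)-1,4-bis(4-acetoxy-3-methoxyphenyl)-2,3-divinylbutane-1,4-diol, via mono-adduct borate 7 (not isolated), via bis(borate) 8 (not isolated)
Conditions: (S)-3,3'-bis(2,4,6-triisopropylphenyl)-1,1'-binaphthyl-2,2'-diyl hydrogen phosphate (10 mol%), 4 Å MS, toluene, −40 → 0 °C; then H2O
Reagents that add atoms: none
Why: Proposed new method: the phosphoric acid hydrogen-bonds to a pinacol oxygen of 5 and to the formyl hydrogen of 6, and the activated boronate delivers its gamma carbon C8 to the Si face of the aldehyde through a closed six-membered chair, so that the C=C bond moves outward to become the C9 vinyl group and mono-adduct 7 still holds an (E)-allylboronate whose gamma carbon is C8'; a second, slower pass through the same chair forms C7'–C8' and gives 8, which water hydrolyses to 9. The closest known reaction types are the chiral-phosphoric-acid-catalysed anti-selective (E)-crotylboration of aryl aldehydes and the gamma-selective addition of pentadienylboronates, whereas their twofold use from both ends of one dienediyl bis(boronate) has not been shown. No ring is closed. C7 and C7' (both S) are set by the aldehyde face that the catalyst exposes, and C8 and C8' (both R in 9) follow from the E geometry with the aryl group equatorial in the chair, which is the anti relation, so the same sense at both ends can only give the C2-symmetric isomer. The step needs gamma rather than alpha or epsilon attack, secured by the cyclic boron-to-oxygen transition state, anti selectivity, secured by the E,E geometry of 5, and catalyst control over the resident C8 centre in the second addition, which is helped because the E alkene has only hydrogen cis to C8 (little allylic strain) and the rotamer with C7 anti to the incoming aldehyde, H8 facing its aryl group and the vinyl group over the alkene already leads to 9. Molecules that react with the wrong sense at one end become the meso diastereomer, which chromatography removes, so the enantiomeric purity of 9 should exceed that of a single addition.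

Step 4
Reactants: 9 (1S,2R,3R,4S)-1,4-bis(4-acetoxy-3-methoxyphenyl)-2,3-divinylbutane-1,4-diol
Product: 12 cis-fused bis-lactol (7S,8R,7'S,8'R)-2,6-bis(4-acetoxy-3-methoxyphenyl)-3,7-dioxabicyclo[3.3.0]octane-4,8-diol (both aryl groups endo; anomer mixture), via bis(ozonide) 10 (not isolated), via dialdehyde 11 (not isolated)
Conditions: O3, CH2Cl2, −78 °C; then Me2S, −78 °C → rt; used without prolonged storage
Reagents that add atoms: ozone, [O-][O+]=O
Why: Criegee ozonolysis of the two monosubstituted alkenes, which are far more reactive than the acetoxy-deactivated arenes, followed by reduction of the ozonides unmasks C9 and C9' as aldehydes that are captured at once by the gamma-hydroxyl of the other half (O7 on C9' and O7' on C9, two 5-exo-trig hemiacetalisations made possible by the cis H8/H8' relation), the only new centres being the two anomeric ones that are erased later.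

Step 5
Reactants: 12 cis-fused bis-lactol
Product: 13 (7S,8R,7'S,8'S)-2,6-bis(4-acetoxy-3-methoxyphenyl)-3,7-dioxabicyclo[3.3.0]octan-4-ol (ring A now an oxolane with C9'H2; ring B still a lactol; anomer mixture)
Conditions: Et3SiH (1.0 equiv), BF3·OEt2 (1.1 equiv), CH2Cl2, −78 °C; aq NaHCO3
Reagents that add atoms: none
Why: Ionic hydrogenation of a lactol (oxocarbenium formation with BF3 and hydride transfer from the silane) is a standard way to turn aryl-substituted furofuran lactols into ethers, the two lactols are homotopic so that reaction at either gives 13, the silane is the limiting reagent with unreacted 12 recycled, the electron-poor acetoxyaryl groups disfavour ionisation of the benzylic C7–O bond, and no stereocentre is formed or touched.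

Step 6
Reactants: 13 oxolane lactol
Product: 16 4-[(2S,3S,4S)-4-[(S)-hydroxy(4-hydroxy-3-methoxyphenyl)methyl]-3-(hydroxymethyl)oxolan-2-yl]-2-methoxyphenol (target), via hydroxy aldehyde 14 (not isolated), via diol diacetate 15 (not isolated)
Conditions: NaBH4, MeOH, 0 °C; then K2CO3 (cat), MeOH, 0 °C → rt; aq NH4Cl
Reagents that add atoms: none
Why: Borohydride traps the ring-opened hydroxy aldehyde tautomer of the remaining lactol and so releases C9H2OH and the C7' hydroxyl, and base-catalysed transesterification with methanol then removes the two aryl acetates under conditions too mild to ionise the benzylic C–O bonds, all four stereocentres being spectators.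

Compound list
1 | hexa-1,5-diene-3,4-diol (dl/meso mixture) | C=CC(O)C(O)C=C | starting material
2 | (2E,4E)-1,6-dibromohexa-2,4-diene | BrC/C=C/C=C/CBr | intermediate
3 | bis(pinacolato)diboron | CC1(C)OB(OC1(C)C)B1OC(C)(C)C(C)(C)O1 | starting material
4 | 2-[(2E,4E)-6-bromohexa-2,4-dienyl]-4,4,5,5-tetramethyl-1,3,2-dioxaborolane (not isolated) | BrC/C=C/C=C/CB1OC(C)(C)C(C)(C)O1 | intermediate
5 | (2E,4E)-hexa-2,4-diene-1,6-diyl bis(pinacolboronate) | CC1(C)OB(C/C=C/C=C/CB2OC(C)(C)C(C)(C)O2)OC1(C)C | intermediate
6 | 4-formyl-2-methoxyphenyl acetate (O-acetylvanillin) | COc1cc(C=O)ccc1OC(C)=O | starting material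
7 | pinacol borate of (1S,2R,3E)-1-(4-acetoxy-3-methoxyphenyl)-5-(pinacolboryl)-2-vinylpent-3-en-1-ol (not isolated) | COc1cc([C@@H](OB2OC(C)(C)C(C)(C)O2)[C@H](C=C)/C=C/CB2OC(C)(C)C(C)(C)O2)ccc1OC(C)=O | intermediate
8 | bis(pinacol borate) of diol 9 (not isolated) | COc1cc([C@@H](OB2OC(C)(C)C(C)(C)O2)[C@H](C=C)[C@@H](C=C)[C@H](OB2OC(C)(C)C(C)(C)O2)c2ccc(OC(C)=O)c(OC)c2)ccc1OC(C)=O | intermediate
9 | (1S,2R,3R,4S)-1,4-bis(4-acetoxy-3-methoxyphenyl)-2,3-divinylbutane-1,4-diol | COc1cc([C@@H](O)[C@H](C=C)[C@@H](C=C)[C@H](O)c2ccc(OC(C)=O)c(OC)c2)ccc1OC(C)=O | intermediate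
10 | bis(1,2,4-trioxolan-3-yl) analogue of 9 (ozonide carbons undefined; not isolated) | COc1cc([C@@H](O)[C@H](C2OOCO2)[C@@H](C2OOCO2)[C@H](O)c2ccc(OC(C)=O)c(OC)c2)ccc1OC(C)=O | intermediate
11 | (2R,3R)-2,3-bis[(S)-(4-acetoxy-3-methoxyphenyl)(hydroxy)methyl]butanedial (not isolated) | COc1cc([C@@H](O)[C@H](C=O)[C@@H](C=O)[C@H](O)c2ccc(OC(C)=O)c(OC)c2)ccc1OC(C)=O | intermediate
12 | (7S,8R,7'S,8'R)-2,6-bis(4-acetoxy-3-methoxyphenyl)-3,7-dioxabicyclo[3.3.0]octane-4,8-diol, cis-fused, aryl groups endo, anomer mixture | COc1cc([C@H]2OC(O)[C@@H]3[C@H]2C(O)O[C@@H]3c2ccc(OC(C)=O)c(OC)c2)ccc1OC(C)=O | intermediate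
13 | (7S,8R,7'S,8'S)-2,6-bis(4-acetoxy-3-methoxyphenyl)-3,7-dioxabicyclo[3.3.0]octan-4-ol, anomer mixture | COc1cc([C@H]2OC[C@@H]3[C@H]2C(O)O[C@@H]3c2ccc(OC(C)=O)c(OC)c2)ccc1OC(C)=O | intermediate
14 | (2S,3R,4S)-2-(4-acetoxy-3-methoxyphenyl)-4-[(S)-(4-acetoxy-3-methoxyphenyl)(hydroxy)methyl]oxolane-3-carbaldehyde (not isolated) | COc1cc([C@@H](O)[C@@H]2CO[C@H](c3ccc(OC(C)=O)c(OC)c3)[C@@H]2C=O)ccc1OC(C)=O | intermediate
15 | bis(aryl acetate) of the target, (7S,8S,7'S,8'S) (not isolated) | COc1cc([C@@H](O)[C@@H]2CO[C@H](c3ccc(OC(C)=O)c(OC)c3)[C@@H]2CO)ccc1OC(C)=O | intermediate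
16 | 4-[(2S,3S,4S)-4-[(S)-hydroxy(4-hydroxy-3-methoxyphenyl)methyl]-3-(hydroxymethyl)oxolan-2-yl]-2-methoxyphenol | COc1cc([C@@H](O)[C@@H]2CO[C@H](c3ccc(O)c(OC)c3)[C@@H]2CO)ccc1O | target

Total step count: 6. Longest linear sequence: 6 steps (1 → 2 → 5 → 9 → 12 → 13 → 16).

Steps most likely to fail

Step 3. The second addition may be slow at the hindered gamma carbon. The reactive pentadienyl-type boronate may also add without the catalyst. The resident C8 centre may outweigh the catalyst, which would erode both enantio- and diastereocontrol. The fallback moves absolute control from a catalyst to a stoichiometric auxiliary on boron, which is established chemistry for (E)-gamma-substituted allylboronates. It sets out from 5. Transesterification with diethanolamine (Et2O, rt) should precipitate the bis(diethanolamine) boronate F1. Exchange with diisopropyl (2R,3R)-tartrate in Et2O/brine should give the bis(tartrate) boronate F2. Its electron-poor boron reacts with 6 in toluene over 4 Å MS at −78 °C without any catalyst, through the same chair (anti) and with the Si-face preference of the (R,R)-tartrate. Aqueous work-up comes back to the route at 9. The double addition and a crystallisation are relied on to upgrade the enantiomeric purity.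

Step 5. The second, equally reactive lactol may be reduced as well. The Lewis acid may also ionise the benzylic C7–O bond, with loss of the cis C7/C8 relation. The fallback replaces the ionic deoxygenation by a neutral, radical one. It sets out from 12. PhSSPh and Bu3P (one equivalent each, THF, 0 °C) should exchange one anomeric hydroxyl for a phenylsulfanyl group and give the lactol phenyl thioacetal F3, which is separated from recyclable 12. Bu3SnH with AIBN in toluene at 80 °C then replaces sulfur by hydrogen through the alpha-alkoxy radical. The route is rejoined at 13.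

Step 2. At the stage of 4, boron and bromide may be lost across the diene by reductive 1,6-elimination from the pi-allyl intermediate. Allyl–allyl coupling between boronate and bromide is a second risk. The fallback avoids pi-allyl palladium species and forms the C–B bonds by gamma-selective boryl substitution with monovalent copper. It sets out from 1. Methyl chloroformate and pyridine (CH2Cl2, 0 °C) should give the bis(methyl carbonate) F4. Treatment with 3, CuCl, KOtBu and 4,5-bis(diphenylphosphino)-9,9-dimethylxanthene (THF, rt) adds boron to each terminal CH2 and expels each carbonate with alkene transposition (formal SN2', E-selective). The route is rejoined at 5.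

Further compounds
F1 | step 3 | (2E,4E)-hexa-2,4-diene-1,6-diyl bis(1,3,6,2-dioxazaborocane) (bis(diethanolamine) boronate) | O1CCNCCOB1C/C=C/C=C/CB1OCCNCCO1
F2 | step 3 | (2E,4E)-hexa-2,4-diene-1,6-diyl bis[(4R,5R)-4,5-bis(isopropoxycarbonyl)-1,3,2-dioxaborolane] | O1[C@@H](C(=O)OC(C)C)[C@H](C(=O)OC(C)C)OB1C/C=C/C=C/CB1O[C@@H](C(=O)OC(C)C)[C@H](C(=O)OC(C)C)O1
F3 | step 5 | (7S,8R,7'S,8'R)-2,6-bis(4-acetoxy-3-methoxyphenyl)-8-(phenylsulfanyl)-3,7-dioxabicyclo[3.3.0]octan-4-ol (anomeric centres undefined) | COc1cc([C@H]2OC(Sc4ccccc4)[C@@H]3[C@H]2C(O)O[C@@H]3c2ccc(OC(C)=O)c(OC)c2)ccc1OC(C)=O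
F4 | step 2 | hexa-1,5-diene-3,4-diyl bis(methyl carbonate) (dl/meso mixture) | COC(=O)OC(C=C)C(C=C)OC(=O)OC
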